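The data were generated by integration from invented constants; scatter was added.

Oak is charged 2.20 times as concentrated as cedar, at equal equivalents, and I want the target in a flask charged between them.

| setting | cedar | oak | flask |
|---|---|---|---|
| substrate | 0.10 M | 0.22 M | 0.15 M |
| first nucleophile | 3 equiv | 3 equiv | 3.00 equiv |
| second nucleophile | 0.80 equiv | 0.80 equiv | 0.800 equiv |
| remark | run made earlier | run made earlier |  |
| time |  |  | 5.0 d |

| run | time / d | target / % | substrate / % |
|---|---|---|---|
| cedar | 0.250 | 0.8 | 97.7 |
| cedar | 0.417 | 2.4 | 96.2 |
| cedar | 0.625 | 2.7 | 95.1 |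
| cedar | 1.04 | 3.5 | 91.6 |
| cedar | 1.67 | 4.2 | 87.7 |
| cedar | 3.00 | 8.7 | 78.3 |
| oak | 0.500 | 3.1 | 94.2 |
| oak | 1.04 | 4.9 | 87.5 |
| oak | 1.67 | 7.2 | 81.7 |
| oak | 2.08 | 8.4 | 76.8 |
| oak | 2.50 | 9.3 | 72.1 |
| oak | 3.00 | 10.5 | 67.8 |

(scatter of a reading: 0.5 percentage points)

* amount of target in percent of the substrate charged, at 12 h, 40 h, 3.0 d and 5.0 d

- the numbers in the tables scatter with a standard deviation of 0.5 percentage points

Each run decays like a first-order one. The last substrate reading gives a constant of 0.0815 /d in cedar and 0.130 /d in oak, and oak's constant gives 87.4% at 1.04 d, against the reading 87.5%. Yet a true first order would give both runs one constant, and oak's is 1.60 times cedar's.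

The two facts fit if a concentration other than [substrate] enters the rate. If each target takes one first nucleophile, the target in oak at 3.00 d has used hardly any of that charge, so [first nucleophile] stands nearly still within oak, which suits a pseudo-first-order decay, while between the runs it follows the charge, as [second nucleophile] does at equal equivalents. I call the power of the charge that carries one run's constant to the other's the apparent order, and read it as 0.587. I take a value below one to mean that capture competes with a return.

For this flask the apparent order gives 0.103 /d, so I expect 59.6% of the substrate at 5.0 d. Target took 40.1% of the substrate consumed in cedar and 32.6% in oak at 3.00 d. Held at these shares, I reckon 8.67% to 10.7% at 3.0 d and 13.2% to 16.2% at 5.0 d.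

The forecast gives 2.6%, 5.7%, 9.2% and 13%: “Beyond 3 d the slope should ease”. At 5.0 d we part, its single value against my range.

The flask gives 2.22%, 6.58%, 9.98% and 13.1% of target, so the forecast holds within the tolerance, and 58.5% of the substrate stands at 5.00 d, where the apparent order of 0.587 gave 59.6%. substrate ⇌ intermediate (K = 0.0130, k = 0.00790 /h); first nucleophile + intermediate → target (k = 0.720 /M/h); second nucleophile + intermediate → other capture product (k = 1.80 /M/h); substrate + target → side product A (k = 0.0710 /M/h); second nucleophile ⇌ dormant form (K = 0.560, k = 0.0110 /h); intermediate → side product B (k = 0.0470 /h)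

In this flask at 2.08 d, the intermediate falls back 1.2 times faster than it goes on. A fraction of 0.547 of the intermediate formed at that time returns to substrate.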